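A small charge of single-handed free catalyst turns a racemic substrate into product in two flasks that differ in temperature, and the left-handed form reacts faster than the right-handed one.

    reagent + free catalyst + left-handed substrate → free catalyst + left-handed product (k1 = 2.13 /M²/s, Ea1 = 43.0 kJ/mol)
    reagent + free catalyst + right-handed substrate → free catalyst + right-handed product (k2 = 0.278 /M²/s, Ea2 = 45.0 kJ/mol)
    left-handed substrate + racemization catalyst ⇌ right-handed substrate + racemization catalyst, rate k3*[racemization catalyst]*[left-handed substrate] forward; the back reaction follows from the equilibrium constant (k3 = 0.0105 /M/s, Ea3 = 50.0 kJ/mol)
    reagent → decomposition product (k4 = 3.18 × 10⁻⁸ /s, Ea4 = 108 kJ/mol)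
    racemization catalyst + impurity → spent catalyst (k5 = 0.167 /M/s, Ea5 = 50.0 kJ/mol)
    left-handed product ⇌ right-handed product (k6 = 2.13 × 10⁻⁶ /s, Ea6 = 105 kJ/mol)
    (constants at 0 °C)

| setting | midnight | autumn |
|---|---|---|
| left-handed substrate | 0.057 M | 0.057 M |
| reagent | 0.114 M | 0.114 M |
| free catalyst | 1.1 mM | 1.1 mM |
| racemization catalyst | 0.57 mM | 0.57 mM |
| impurity | 0.78 mM | 0.78 mM |
| right-handed substrate | 0.057 M | 0.057 M |
| temperature | −25 °C | 0 °C |
| time | 40 h | 40 h |

- free catalyst is single-handed; left-handed substrate and right-handed substrate are mirror images of each other, charged as a racemate, each of them at the stated concentration
- at 0 °C the constants are as listed, elsewhere as the activation energies make them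
- an excess is below zero if the other one leads

1. the flask with the highest excess of left-handed product over right-handed product ("all alike" if they lie within 1.5 percentage points) (midnight / autumn / all alike)
2. excess of left-handed product over right-handed product at the end, midnight
3. excess of left-handed product over right-handed product at the end, autumn

I draw the excess as a curve, leaving the racemization of the substrate aside. At the start the two substrates stand equal, so the excess being made follows from the selectivity factor s, the left-handed constant over the right-handed one:

autumn: s = 7.66, e = (s − 1)/(s + 1) = 76.9%
midnight: s = 8.37, e = 78.7%

The left-handed substrate is used faster, so the rate ratio s·c(left-handed substrate)/c(right-handed substrate) falls. The knee comes when this ratio reaches 1: the two products are then made equally fast and the excess stops growing in amount. For midnight this happens at c(right-handed substrate) = 0.0427 M.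

The reagent charge equals both substrates together. I take c(reagent) = c(right-handed substrate) throughout, which is the balance once the left-handed substrate has reacted and a rough stand-in before that, so the tail is second order in that one concentration:

1/c(right-handed substrate) = 1/0.057 M + k·c(free catalyst)·t
autumn: c(right-handed substrate) = 0.0162 M
midnight: c(right-handed substrate) = 0.0425 M

So midnight ends about at its knee, with c(left-handed substrate) = 0.00489 M, while autumn runs far past it. Counting what has reacted, the excess before any fading is 56.5% for midnight and 16.6% for autumn.

Then comes the fading. In autumn an excess shrinks over the run to 0.541 of itself. This is the kept share K, the part of a product excess already standing at the start that outlasts the run, exp(−2·k·t) with k the constant of the product step. The relaxation half-life in autumn is 45.2 h, against a run of 40 h. At midnight that constant is smaller by a factor 105, so K = 0.994. Multiplying, I commit to 56.2% for midnight and 8.99% for autumn, so midnight leads.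

The forecast also says midnight, with 53% for midnight and 7% for autumn, lower than mine on both. Its ground for autumn is that “the reaction goes much further”.

The simulation gives midnight, with 52.4% for midnight and 7.63% for autumn after 40.0 h.

The forecast stands within tolerance on both flasks, and mine is high by 3.8 percentage points and 1.4 points. A neighbour flask, like autumn but with 0.029 M of reagent, has enough for a quarter of the substrate, so I take the starting e for its excess: K·e = 41.6%. That flask gives 40.3%, with its reagent down to 0% and right-handed substrate still at 45.5%.

The numbers stand for no real mixture, and the outcome is calculated.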